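**Retrosynthetic overview**

1. The target is ring A (5,6-dihydro-2H-pyran-2-one, O1 and C2–C6) with a C1′–C15′ chain on C6. Ring A, its only ring, is closed late by ring-closing metathesis of a C6–O acrylate onto the allyl terminus (C4–C5), followed by silyl ether removal.
2. The acyclic precursor is cut in one operation into four components: (S)-3-(PMB-oxy)hex-5-enal (C4, C5, C6, C1′, C2′ and the future O1), two acetaldehyde units as a supersilyl enol ether (C3′/C4′ and C5′/C6′) and nonylmagnesium bromide (C7′–C15′). The bonds C2′–C3′, C4′–C5′ and finally C6′–C7′ (carbinol carbon to nonyl CH2) form together with the stereocentres C2′, C4′ and C6′.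
3. Enabling feature: C2′, C4′ and C6′ are an all-syn 1,3,5-triol of head-to-tail –CH(O)–CH2– units ending in a carbinol (C6′) that carries an unfunctionalised linear alkyl chain, and the ring oxygen on C6 is 1,3-anti to the C2′ oxygen. An ether on C6 can therefore seed anti induction, each new bulky siloxy group can relay syn induction, and a plain alkyl Grignard reagent can terminate the chain.
4. The aldehyde comes from 3-(PMB-oxy)propan-1-ol by enantioselective allylation (sets C6) and PMB transposition.
5. Ring order: a temporary 1,3-dioxane (formed in step 2, opened in step 3), then ring A (step 11).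

Key step: step 6

Assumption: 3-[(4-methoxybenzyl)oxy]propan-1-ol, chlorotris(trimethylsilyl)silane and ethereal nonylmagnesium bromide are taken as commercial; PMB = 4-methoxybenzyl, TBS = tert-butyldimethylsilyl, supersilyl = tris(trimethylsilyl)silyl.

**Route**

Step 1
Reactants: 1 3-[(4-methoxybenzyl)oxy]propan-1-ol; 2 allyl acetate
Product: 3 (S)-1-[(4-methoxybenzyl)oxy]hex-5-en-3-ol
Conditions: [Ir(cod)Cl]2 (2.5 mol%), (S)-Cl,MeO-BIPHEP (5 mol%), 4-chloro-3-nitrobenzoic acid (10 mol%), Cs2CO3 (20 mol%), THF, 100 °C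
Reagents that add atoms: none
Why: Krische allylation (iridium-catalysed transfer-hydrogenative carbonyl allylation from the alcohol oxidation level): the alcohol is dehydrogenated in situ and the chiral allyliridium species formed from [Ir(cod)Cl]2, ligand and nitrobenzoic acid adds to one face of the transient aldehyde, so the ligand sets the carbinol as (S) (the ligand antipode is the one chosen to give this sense).

Step 2
Reactants: 3 (S)-1-[(4-methoxybenzyl)oxy]hex-5-en-3-ol
Product: 4 (2R,4S)-2-(4-methoxyphenyl)-4-(prop-2-en-1-yl)-1,3-dioxane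
Conditions: DDQ (1.2 equiv), 4 Å molecular sieves, CH2Cl2, 0 °C
Reagents that add atoms: none
Why: Oxidative acetalisation of a PMB ether (Oikawa–Yonemitsu type): DDQ abstracts benzylic hydride and the 1,3-disposed hydroxyl traps the oxocarbenium ion as the six-membered 4-methoxybenzylidene acetal, whose new acetal centre should be cis (both substituents equatorial) and is destroyed in the next step.

Step 3
Reactants: 4 (2R,4S)-2-(4-methoxyphenyl)-4-(prop-2-en-1-yl)-1,3-dioxane
Product: 5 (S)-3-[(4-methoxybenzyl)oxy]hex-5-en-1-ol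
Conditions: (i-Bu)2AlH (3 equiv), CH2Cl2, −78 → 0 °C; aq. KNaC4H4O6 work-up
Reagents that add atoms: none
Why: Regioselective reductive acetal opening: the aluminium hydride coordinates the less hindered primary oxygen, that C–O bond ionises and hydride quenches the oxocarbenium ion, which leaves the PMB group on the secondary oxygen.

Step 4
Reactants: 5 (S)-3-[(4-methoxybenzyl)oxy]hex-5-en-1-ol
Product: 6 (S)-3-[(4-methoxybenzyl)oxy]hex-5-enal
Conditions: Dess–Martin periodinane (1.2 equiv), CH2Cl2, 0 °C → rt; used without chromatography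
Reagents that add atoms: none
Why: Dess–Martin oxidation under near-neutral conditions gives the β-alkoxy aldehyde without β-elimination of the PMB ether, and the stereocentre, being β to the carbonyl, cannot epimerise.

Step 5
Reactants: 7 tetrahydrofuran; 8 chlorotris(trimethylsilyl)silane
Product: 10 ethenyloxytris(trimethylsilyl)silane (supersilyl enol ether of acetaldehyde), via lithium ethenolate 9 (not isolated)
Conditions: n-BuLi (hexanes), neat 7, 25 °C, 16 h; then 8, 0 °C → rt; distillation
Reagents that add atoms: none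
Why: α-Lithiation of tetrahydrofuran followed by [3+2] cycloreversion is the standard source of the lithium enolate of acetaldehyde, which is O-silylated by the bulky chlorosilane to give the enol ether.

Step 6
Reactants: 6 (S)-3-[(4-methoxybenzyl)oxy]hex-5-enal; 10 ethenyloxytris(trimethylsilyl)silane (2.1 equiv); 11 nonylmagnesium bromide
Product: 14 (4S,6R,8S,10S)-4-[(4-methoxybenzyl)oxy]-6,8-bis{[tris(trimethylsilyl)silyl]oxy}nonadec-1-en-10-ol, via mono-aldol aldehyde 12 (not isolated), via bis-aldol aldehyde 13 (not isolated)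
Conditions: HNTf2 (0.1 mol%), CH2Cl2, −78 → −20 °C; then 11 (1.5 equiv, Et2O), −78 °C; aq. NH4Cl
Reagents that add atoms: none
Why: HNTf2 protodesilylates a trace of 10 to (Me3Si)3SiNTf2, which activates the aldehyde for Mukaiyama aldol addition of 10; transfer of the supersilyl group to the new aldolate oxygen regenerates the silyl Lewis acid and unveils the next aldehyde, so two enol ether units are joined head to tail (C6–C7 and C8–C9 of 14) before the remaining aldehyde is captured by the Grignard reagent (C10–C11, the bond between the carbinol carbon and the nonyl chain). The closest known reaction type is the supersilyl-governed aldehyde cross-aldol cascade with one-pot organomagnesium termination (sequential Mukaiyama aldol–Grignard addition). No ring is closed. C6 should be set by 1,3-anti induction from the C4 PMB ether (polar, dipole-minimised model for β-alkoxy aldehydes under a non-chelating Lewis acid), C8 by the 1,3-syn preference imposed by the very bulky C6 supersiloxy group, and C10 in the same way by the C8 supersiloxy group, which shields one face of the aldehyde towards the Grignard reagent. The step needs chain-length control and chemoselective 1,2-addition: each supersiloxy aldehyde is a poorer electrophile than its precursor, so with two equivalents of 10 the cascade should halt at 13, and the PMB ether, terminal alkene and silyl ethers are inert to the Grignard reagent at low temperature.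

Step 7
Reactants: 14 (4S,6R,8S,10S)-4-[(4-methoxybenzyl)oxy]-6,8-bis{[tris(trimethylsilyl)silyl]oxy}nonadec-1-en-10-ol
Product: 15 (4S,6S,8S,10S)-4-[(4-methoxybenzyl)oxy]nonadec-1-ene-6,8,10-triol
Conditions: Bu4NF (4 equiv), THF, 0 °C → rt
Reagents that add atoms: none
Why: Fluoride-induced cleavage of the supersilyl ethers (labile to Bu4NF although stable to acid and organometallics) frees the all-syn triol at a stage where no base-sensitive function is present.

Step 8
Reactants: 15 (4S,6S,8S,10S)-4-[(4-methoxybenzyl)oxy]nonadec-1-ene-6,8,10-triol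
Product: 16 (4S,6R,8S,10S)-6,8,10-tris[(tert-butyldimethylsilyl)oxy]-4-[(4-methoxybenzyl)oxy]nonadec-1-ene
Conditions: TBSOTf (3.6 equiv), 2,6-lutidine, CH2Cl2, −78 → 0 °C
Reagents that add atoms: tert-butyldimethylsilyl trifluoromethanesulfonate, CC(C)(C)[Si](C)(C)OS(=O)(=O)C(F)(F)F
Why: Exhaustive silylation with the silyl triflate converts the three secondary hydroxyls into TBS ethers, a set that survives DDQ, acylation and metathesis and leaves under mild acidic fluoride at the end.

Step 9
Reactants: 16 (4S,6R,8S,10S)-6,8,10-tris[(tert-butyldimethylsilyl)oxy]-4-[(4-methoxybenzyl)oxy]nonadec-1-ene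
Product: 17 (4S,6R,8S,10S)-6,8,10-tris[(tert-butyldimethylsilyl)oxy]nonadec-1-en-4-ol
Conditions: DDQ (1.5 equiv), CH2Cl2/aq. NaH2PO4–Na2HPO4 buffer (pH 7), 0 °C
Reagents that add atoms: none
Why: Oxidative PMB cleavage by DDQ (benzylic hydride abstraction, then hydrolysis of the oxocarbenium ion) is selective for the electron-rich benzyl ether in the presence of TBS ethers and the terminal alkene.

Step 10
Reactants: 17 (4S,6R,8S,10S)-6,8,10-tris[(tert-butyldimethylsilyl)oxy]nonadec-1-en-4-ol; 18 acryloyl chloride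
Product: 19 (4S,6R,8S,10S)-6,8,10-tris[(tert-butyldimethylsilyl)oxy]nonadec-1-en-4-yl prop-2-enoate
Conditions: i-Pr2NEt, DMAP (cat.), CH2Cl2, −78 → 0 °C
Reagents that add atoms: none
Why: Standard O-acylation of the secondary homoallylic alcohol with an acid chloride under amine base installs the second olefin for ring closure without touching the stereocentre.

Step 11
Reactants: 19 (4S,6R,8S,10S)-6,8,10-tris[(tert-butyldimethylsilyl)oxy]nonadec-1-en-4-yl prop-2-enoate
Product: 20 (6S)-6-{(2R,4S,6S)-2,4,6-tris[(tert-butyldimethylsilyl)oxy]pentadecyl}-5,6-dihydro-2H-pyran-2-one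
Conditions: second-generation Grubbs catalyst (H2IMes)(PCy3)Cl2Ru=CHPh (5 mol%), CH2Cl2 (2 mM), 40 °C
Reagents that add atoms: none
Why: Ring-closing metathesis of the acrylate with the homoallylic terminal alkene closes the six-membered α,β-unsaturated δ-lactone (ring A), driven by loss of ethene, the ring olefin being necessarily cis.

Step 12
Reactants: 20 (6S)-6-{(2R,4S,6S)-2,4,6-tris[(tert-butyldimethylsilyl)oxy]pentadecyl}-5,6-dihydro-2H-pyran-2-one
Product: 21 (6S)-6-[(2S,4S,6S)-2,4,6-trihydroxypentadecyl]-5,6-dihydro-2H-pyran-2-one (target)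
Conditions: 48% aq. HF, MeCN, 0 °C → rt
Reagents that add atoms: none
Why: Acidic fluoride cleaves the three TBS ethers without opening the lactone and without the base-mediated conjugate addition of a liberated hydroxyl that basic fluoride could trigger.

**Compound list**

1 | 3-[(4-methoxybenzyl)oxy]propan-1-ol | COc1ccc(COCCCO)cc1 | starting material
2 | allyl acetate | CC(=O)OCC=C | starting material
3 | (S)-1-[(4-methoxybenzyl)oxy]hex-5-en-3-ol | COc1ccc(COCC[C@@H](O)CC=C)cc1 | intermediate
4 | (2R,4S)-2-(4-methoxyphenyl)-4-(prop-2-en-1-yl)-1,3-dioxane | C=CC[C@H]1CCO[C@@H](c2ccc(OC)cc2)O1 | intermediate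
5 | (S)-3-[(4-methoxybenzyl)oxy]hex-5-en-1-ol | OCC[C@@H](OCc1ccc(OC)cc1)CC=C | intermediate
6 | (S)-3-[(4-methoxybenzyl)oxy]hex-5-enal | O=CC[C@@H](OCc1ccc(OC)cc1)CC=C | intermediate
7 | tetrahydrofuran | C1CCOC1 | starting material
8 | chlorotris(trimethylsilyl)silane | C[Si](C)(C)[Si](Cl)([Si](C)(C)C)[Si](C)(C)C | starting material
9 | lithium ethenolate (not isolated) | [Li+].[O-]C=C | intermediate
10 | ethenyloxytris(trimethylsilyl)silane | C=CO[Si]([Si](C)(C)C)([Si](C)(C)C)[Si](C)(C)C | intermediate
11 | nonylmagnesium bromide | CCCCCCCCC[Mg]Br | starting material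
12 | (3R,5S)-5-[(4-methoxybenzyl)oxy]-3-{[tris(trimethylsilyl)silyl]oxy}oct-7-enal (not isolated) | O=CC[C@H](O[Si]([Si](C)(C)C)([Si](C)(C)C)[Si](C)(C)C)C[C@@H](OCc1ccc(OC)cc1)CC=C | intermediate
13 | (3R,5R,7S)-7-[(4-methoxybenzyl)oxy]-3,5-bis{[tris(trimethylsilyl)silyl]oxy}dec-9-enal (not isolated) | O=CC[C@H](O[Si]([Si](C)(C)C)([Si](C)(C)C)[Si](C)(C)C)C[C@H](O[Si]([Si](C)(C)C)([Si](C)(C)C)[Si](C)(C)C)C[C@@H](OCc1ccc(OC)cc1)CC=C | intermediate
14 | (4S,6R,8S,10S)-4-[(4-methoxybenzyl)oxy]-6,8-bis{[tris(trimethylsilyl)silyl]oxy}nonadec-1-en-10-ol | CCCCCCCCC[C@H](O)C[C@H](O[Si]([Si](C)(C)C)([Si](C)(C)C)[Si](C)(C)C)C[C@H](O[Si]([Si](C)(C)C)([Si](C)(C)C)[Si](C)(C)C)C[C@@H](OCc1ccc(OC)cc1)CC=C | intermediate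
15 | (4S,6S,8S,10S)-4-[(4-methoxybenzyl)oxy]nonadec-1-ene-6,8,10-triol | CCCCCCCCC[C@H](O)C[C@H](O)C[C@H](O)C[C@@H](OCc1ccc(OC)cc1)CC=C | intermediate
16 | (4S,6R,8S,10S)-6,8,10-tris[(tert-butyldimethylsilyl)oxy]-4-[(4-methoxybenzyl)oxy]nonadec-1-ene | CCCCCCCCC[C@H](O[Si](C)(C)C(C)(C)C)C[C@H](O[Si](C)(C)C(C)(C)C)C[C@H](O[Si](C)(C)C(C)(C)C)C[C@@H](OCc1ccc(OC)cc1)CC=C | intermediate
17 | (4S,6R,8S,10S)-6,8,10-tris[(tert-butyldimethylsilyl)oxy]nonadec-1-en-4-ol | CCCCCCCCC[C@H](O[Si](C)(C)C(C)(C)C)C[C@H](O[Si](C)(C)C(C)(C)C)C[C@H](O[Si](C)(C)C(C)(C)C)C[C@@H](O)CC=C | intermediate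
18 | acryloyl chloride | C=CC(=O)Cl | starting material
19 | (4S,6R,8S,10S)-6,8,10-tris[(tert-butyldimethylsilyl)oxy]nonadec-1-en-4-yl prop-2-enoate | CCCCCCCCC[C@H](O[Si](C)(C)C(C)(C)C)C[C@H](O[Si](C)(C)C(C)(C)C)C[C@H](O[Si](C)(C)C(C)(C)C)C[C@@H](OC(=O)C=C)CC=C | intermediate
20 | (6S)-6-{(2R,4S,6S)-2,4,6-tris[(tert-butyldimethylsilyl)oxy]pentadecyl}-5,6-dihydro-2H-pyran-2-one | CCCCCCCCC[C@H](O[Si](C)(C)C(C)(C)C)C[C@H](O[Si](C)(C)C(C)(C)C)C[C@H](O[Si](C)(C)C(C)(C)C)C[C@@H]1CC=CC(=O)O1 | intermediate
21 | (6S)-6-[(2S,4S,6S)-2,4,6-trihydroxypentadecyl]-5,6-dihydro-2H-pyran-2-one | CCCCCCCCC[C@H](O)C[C@H](O)C[C@H](O)C[C@@H]1CC=CC(=O)O1 | target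

**Step count and risks**

Total step count: 12. Longest linear sequence: 11 (steps 1–4 and 6–12); step 5 is a one-step side branch.

Steps most likely to fail:

Step 6. The stereochemical relay may leak at its first link: with a small, unsubstituted enol ether the dipole-controlled 1,3-anti bias of the PMB ether may be modest, and the strongly Lewis acidic silyl triflimide may begin to ionise the PMB ether. Either process would lower the diastereomeric purity of everything downstream. The fallback sets out from 6 and takes the first addition out of the cascade under chelation control. A Mukaiyama aldol of 6 with 1-(tert-butylsulfanyl)-1-(trimethylsilyloxy)ethene promoted by Me2AlCl (CH2Cl2, −78 °C) proceeds through a six-membered chelate between the aldehyde and PMB-ether oxygens, which exposes the face anti to the allyl-bearing centre and should give S-tert-butyl (3R,5S)-3-hydroxy-5-[(4-methoxybenzyl)oxy]oct-7-enethioate F1. Silylation with 8 (imidazole, DMAP, DMF) gives S-tert-butyl (3R,5S)-5-[(4-methoxybenzyl)oxy]-3-{[tris(trimethylsilyl)silyl]oxy}oct-7-enethioate F2, and (i-Bu)2AlH (CH2Cl2, −78 °C) reduces the thioester to the aldehyde. The fallback comes back to the route at 12, now isolated, which is taken through the rest of step 6 (one equivalent of 10, then 11) to 14.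

Step 12. Once the side-chain hydroxyls are free, the C2′ hydroxyl may add in conjugate fashion to C4 of the enoate (bridged bicyclic ether), or the lactone may be opened during the prolonged exposure needed to remove the most hindered silyl ether. The fallback sets out from 19 and reverses the order of events so that the enoate lactone never meets fluoride. HF·pyridine (THF/pyridine, 0 °C → rt) desilylates the acyclic acrylate to (4S,6S,8S,10S)-6,8,10-trihydroxynonadec-1-en-4-yl prop-2-enoate F3. Ring-closing metathesis of this free triol with the second-generation Grubbs catalyst (H2IMes)(PCy3)Cl2Ru=CHPh (CH2Cl2, 40 °C, high dilution) then forms ring A under neutral conditions, and the fallback comes back to the route at 21.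

Step 11. Ring closure may stall through chelation of the ruthenium carbene to the acrylate carbonyl next to the bulky silyloxy groups, with intermolecular cross-metathesis to dimers taking over. The fallback sets out from 16 and builds ring A by olefination and lactonisation instead. Ozonolysis (O3, CH2Cl2, −78 °C; PPh3) gives (3R,5R,7S,9S)-5,7,9-tris[(tert-butyldimethylsilyl)oxy]-3-[(4-methoxybenzyl)oxy]octadecanal F4. Still–Gennari olefination with methyl bis(2,2,2-trifluoroethyl)phosphonoacetate (KN(SiMe3)2, 18-crown-6, THF, −78 °C) gives methyl (2Z,5S,7R,9S,11S)-7,9,11-tris[(tert-butyldimethylsilyl)oxy]-5-[(4-methoxybenzyl)oxy]icos-2-enoate F5. DDQ (CH2Cl2/pH 7 buffer) then unmasks methyl (2Z,5S,7R,9S,11S)-7,9,11-tris[(tert-butyldimethylsilyl)oxy]-5-hydroxyicos-2-enoate F6, which lactonises on the cis enoate (cat. pyridinium p-toluenesulfonate, toluene, 60 °C), and the fallback comes back to the route at 20.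

Further compounds

F1 | step 6 | S-tert-butyl (3R,5S)-3-hydroxy-5-[(4-methoxybenzyl)oxy]oct-7-enethioate | CC(C)(C)SC(=O)C[C@H](O)C[C@@H](OCc1ccc(OC)cc1)CC=C
F2 | step 6 | S-tert-butyl (3R,5S)-5-[(4-methoxybenzyl)oxy]-3-{[tris(trimethylsilyl)silyl]oxy}oct-7-enethioate | CC(C)(C)SC(=O)C[C@H](O[Si]([Si](C)(C)C)([Si](C)(C)C)[Si](C)(C)C)C[C@@H](OCc1ccc(OC)cc1)CC=C
F3 | step 12 | (4S,6S,8S,10S)-6,8,10-trihydroxynonadec-1-en-4-yl prop-2-enoate | CCCCCCCCC[C@H](O)C[C@H](O)C[C@H](O)C[C@@H](OC(=O)C=C)CC=C
F4 | step 11 | (3R,5R,7S,9S)-5,7,9-tris[(tert-butyldimethylsilyl)oxy]-3-[(4-methoxybenzyl)oxy]octadecanal | CCCCCCCCC[C@H](O[Si](C)(C)C(C)(C)C)C[C@H](O[Si](C)(C)C(C)(C)C)C[C@H](O[Si](C)(C)C(C)(C)C)C[C@@H](OCc1ccc(OC)cc1)CC=O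
F5 | step 11 | methyl (2Z,5S,7R,9S,11S)-7,9,11-tris[(tert-butyldimethylsilyl)oxy]-5-[(4-methoxybenzyl)oxy]icos-2-enoate | CCCCCCCCC[C@H](O[Si](C)(C)C(C)(C)C)C[C@H](O[Si](C)(C)C(C)(C)C)C[C@H](O[Si](C)(C)C(C)(C)C)C[C@@H](OCc1ccc(OC)cc1)C/C=C\C(=O)OC
F6 | step 11 | methyl (2Z,5S,7R,9S,11S)-7,9,11-tris[(tert-butyldimethylsilyl)oxy]-5-hydroxyicos-2-enoate | CCCCCCCCC[C@H](O[Si](C)(C)C(C)(C)C)C[C@H](O[Si](C)(C)C(C)(C)C)C[C@H](O[Si](C)(C)C(C)(C)C)C[C@@H](O)C/C=C\C(=O)OC
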